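**Plan**
1. Retrosynthetic cuts, in order: the ring B O–CH2OMe bond (protecting group), the pyran C3''=C4'' double bond, the chalcone Cα=Cβ bond, then on ring A the O–C2'' ether bond and the C3'–vinyl bond, and on ring B the C3–prenyl bond.
2. Enabling feature: the only C=C of the pyran (C3''=C4'') is a cis-disubstituted alkene lying between ring A carbon C3' and the quaternary carbon C2'' carried by the C4' oxygen. Opening it leaves a 3'-vinyl group and a 4'-O-(1,1-dimethylallyl) ether, two terminal alkenes placed for six-membered ring closure by metathesis.
3. Forward: the ring B aldehyde comes from 4-hydroxybenzaldehyde by ortho C-prenylation and MOM protection. The ring A ketone comes from 2,4-dihydroxyacetophenone by C3 iodination, Suzuki vinylation, 4-O-propargylation and semihydrogenation.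
4. The two fragments are joined by aldol condensation to the open-chain chalcone. The pyran, the only ring built in the route, is closed afterwards by metathesis, and the MOM ether is removed last.
5. Stereochemistry: the target has no stereocentre. The E-enone comes from thermodynamically controlled dehydration in the condensation, and the cis pyran alkene is imposed by the ring.

Key step: step 8

Remark: chalcone numbering is used (ring A = ketone-derived ring, primed; ring B = aldehyde-derived ring, unprimed; pyran atoms double-primed). The aldol adduct of step 7 is racemic and its stereocentre is lost in the same flask.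

**Step 1**
Reactants: 1 4-hydroxybenzaldehyde; 2 prenyl bromide (1-bromo-3-methylbut-2-ene)
Product: 3 4-hydroxy-3-(3-methylbut-2-en-1-yl)benzaldehyde
Conditions: KOH (10% aq.), 0 °C→rt
Reagents that add atoms: none
Why: Ortho C-alkylation of an ambident phenoxide: in water the phenoxide oxygen is strongly hydrogen-bonded, so part of the soft allylic bromide should be attacked by the ortho carbon (the para position is blocked by the formyl group) and the dienone tautomerises back to the phenol; the O-prenyl ether formed alongside is separable and unreacted phenol can be recycled.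

**Step 2**
Reactants: 3 4-hydroxy-3-(3-methylbut-2-en-1-yl)benzaldehyde
Product: 4 4-(methoxymethoxy)-3-(3-methylbut-2-en-1-yl)benzaldehyde
Conditions: MOMCl, i-Pr2NEt, CH2Cl2, 0 °C→rt
Reagents that add atoms: chloromethyl methyl ether (MOMCl), COCCl
Why: Williamson-type O-alkylation (MOM protection) with the reactive α-chloro ether masks the phenol as a base-stable acetal, since the free phenoxide would deactivate the aldehyde in the later aldol condensation.

**Step 3**
Reactants: 5 2,4-dihydroxyacetophenone
Product: 6 1-(2,4-dihydroxy-3-iodophenyl)ethanone
Conditions: I2 (0.4 equiv), HIO3 (0.2 equiv), EtOH/H2O, 35–40 °C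
Reagents that add atoms: iodine, [I][I]; iodic acid, O[I](=O)=O
Why: Electrophilic aromatic iodination in which iodic acid reoxidises the iodide formed; C3 is ortho to both hydroxyl groups and is the established site of monoiodination of this ketone under these conditions.

**Step 4**
Reactants: 6 1-(2,4-dihydroxy-3-iodophenyl)ethanone; 7 potassium vinyltrifluoroborate
Product: 8 1-(3-ethenyl-2,4-dihydroxyphenyl)ethanone
Conditions: PdCl2(dppf)·CH2Cl2 (5 mol %), Cs2CO3, THF/H2O (9:1), degassed, 70 °C
Reagents that add atoms: none
Why: Suzuki–Miyaura cross-coupling (oxidative addition of zerovalent palladium into the C–I bond, vinyl transfer from boron after slow hydrolysis of the trifluoroborate, reductive elimination), placed before any O-alkylation because an ortho-iodoaryl propargyl or allyl ether would be open to intramolecular carbopalladation instead of cross-coupling.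

**Step 5**
Reactants: 8 1-(3-ethenyl-2,4-dihydroxyphenyl)ethanone; 9 3-chloro-3-methylbut-1-yne
Product: 10 1-{3-ethenyl-2-hydroxy-4-[(2-methylbut-3-yn-2-yl)oxy]phenyl}ethanone
Conditions: DBU, CuCl2·2H2O (cat.), MeCN, 0 °C→rt
Reagents that add atoms: none
Why: Copper-catalysed propargylic etherification of a phenol with a tertiary propargylic chloride (copper acetylide/allenylidene pathway), selective for the 4-OH because the 2-OH is hydrogen-bonded to the acetyl carbonyl, less acidic and more hindered; at room temperature the aryl propargyl ether stays far below its Claisen rearrangement temperature.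

**Step 6**
Reactants: 10 1-{3-ethenyl-2-hydroxy-4-[(2-methylbut-3-yn-2-yl)oxy]phenyl}ethanone
Product: 11 1-{3-ethenyl-2-hydroxy-4-[(2-methylbut-3-en-2-yl)oxy]phenyl}ethanone
Conditions: H2 (1 atm, stopped at 1 equiv uptake), Pd/CaCO3 poisoned with Pb(OAc)2, quinoline, EtOAc, rt
Reagents that add atoms: none
Why: Lindlar-type semihydrogenation: the terminal alkyne binds to the poisoned palladium surface much more strongly than an alkene, so with uptake limited to one equivalent it should be reduced to the vinyl group while the styrenyl vinyl group and the ketone are left untouched.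

**Step 7**
Reactants: 11 1-{3-ethenyl-2-hydroxy-4-[(2-methylbut-3-en-2-yl)oxy]phenyl}ethanone; 4 4-(methoxymethoxy)-3-(3-methylbut-2-en-1-yl)benzaldehyde
Product: 13 (E)-2'-hydroxy-4-(methoxymethoxy)-4'-(2-methylbut-3-en-2-yloxy)-3-prenyl-3'-vinylchalcone, via aldol adduct 12 (not isolated)
Conditions: KOH (excess), EtOH, 0 °C→rt; cold dilute acid work-up
Reagents that add atoms: none
Why: Claisen–Schmidt (crossed aldol) condensation: the methyl ketone enolate adds to the non-enolisable aldehyde and the β-hydroxy ketone loses water by E1cB elimination under thermodynamic control to give the E-enone, which erases the racemic carbinol centre; the MOM acetal, the tertiary allyl ether and all alkenes are inert to ethanolic KOH at room temperature.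

**Step 8**
Reactants: 13 (E)-2'-hydroxy-4-(methoxymethoxy)-4'-(2-methylbut-3-en-2-yloxy)-3-prenyl-3'-vinylchalcone
Product: 14 (E)-1-(5-hydroxy-2,2-dimethyl-2H-chromen-6-yl)-3-[4-(methoxymethoxy)-3-(3-methylbut-2-en-1-yl)phenyl]prop-2-en-1-one (paratocarpin B 4-O-methoxymethyl ether)
Conditions: (H2IMes)(PCy3)Cl2Ru=CHPh (second-generation Grubbs catalyst, 5 mol %), CH2Cl2 (0.005 M, degassed), 25→40 °C
Reagents that add atoms: none
Why: Ring-closing olefin metathesis: after loss of PCy3 the ruthenium alkylidene exchanges onto one of the two monosubstituted alkenes (probably the 3'-vinyl group, where the neighbouring ether oxygen can stabilise the new benzylidene), and intramolecular [2+2] cycloaddition with the other vinyl group followed by retro-[2+2] of the ruthenacyclobutane forms C3''=C4'' and returns Ru=CH2 to the cycle, with ethylene as the only by-product. The closest known reaction type is the metathesis closure of 2-vinylaryl allyl ethers to 2H-chromenes. The ring closes as a six-membered ring from a 1,7-diene with the new alkene endocyclic and therefore necessarily cis, and the gem-dimethyl group at C2'' favours the folded, reactive conformer. No stereocentre is created. The step needs chemoselectivity among four kinds of alkene and ring closure over intermolecular reaction: only the two terminal vinyl groups should load the catalyst, the trisubstituted prenyl alkene and the electron-poor conjugated enone react far more slowly, and high dilution suppresses cross-metathesis. Working at 25–40 °C keeps the tertiary allyl aryl ether well below the onset of aromatic Claisen rearrangement to C5'.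

**Step 9**
Reactants: 14 paratocarpin B 4-O-methoxymethyl ether
Product: 15 paratocarpin B
Conditions: HCl (3 M aq.), MeOH, rt
Reagents that add atoms: none
Why: Acid-catalysed acetal cleavage (MOM deprotection) through an oxocarbenium ion trapped by methanol; dilute HCl at room temperature is the usual condition for prenylated 2'-hydroxychalcones and should be mild enough to leave the prenyl group, the chromene and the open chalcone intact.

**Compound list**
1 | 4-hydroxybenzaldehyde | O=Cc1ccc(O)cc1 | starting material
2 | prenyl bromide (1-bromo-3-methylbut-2-ene) | CC(C)=CCBr | starting material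
3 | 4-hydroxy-3-(3-methylbut-2-en-1-yl)benzaldehyde | CC(C)=CCc1cc(C=O)ccc1O | intermediate
4 | 4-(methoxymethoxy)-3-(3-methylbut-2-en-1-yl)benzaldehyde | CC(C)=CCc1cc(C=O)ccc1OCOC | intermediate
5 | 2,4-dihydroxyacetophenone | CC(=O)c1ccc(O)cc1O | starting material
6 | 1-(2,4-dihydroxy-3-iodophenyl)ethanone | CC(=O)c1ccc(O)c(I)c1O | intermediate
7 | potassium vinyltrifluoroborate | C=C[B-](F)(F)F.[K+] | starting material
8 | 1-(3-ethenyl-2,4-dihydroxyphenyl)ethanone | CC(=O)c1ccc(O)c(C=C)c1O | intermediate
9 | 3-chloro-3-methylbut-1-yne | CC(C)(Cl)C#C | starting material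
10 | 1-{3-ethenyl-2-hydroxy-4-[(2-methylbut-3-yn-2-yl)oxy]phenyl}ethanone | CC(=O)c1ccc(OC(C)(C)C#C)c(C=C)c1O | intermediate
11 | 1-{3-ethenyl-2-hydroxy-4-[(2-methylbut-3-en-2-yl)oxy]phenyl}ethanone | CC(=O)c1ccc(OC(C)(C)C=C)c(C=C)c1O | intermediate
12 | 1-{3-ethenyl-2-hydroxy-4-[(2-methylbut-3-en-2-yl)oxy]phenyl}-3-hydroxy-3-[4-(methoxymethoxy)-3-(3-methylbut-2-en-1-yl)phenyl]propan-1-one (racemic aldol adduct, not isolated) | C=Cc1c(OC(C)(C)C=C)ccc(C(=O)CC(O)c2ccc(OCOC)c(CC=C(C)C)c2)c1O | intermediate
13 | (E)-1-{3-ethenyl-2-hydroxy-4-[(2-methylbut-3-en-2-yl)oxy]phenyl}-3-[4-(methoxymethoxy)-3-(3-methylbut-2-en-1-yl)phenyl]prop-2-en-1-one (2'-hydroxy-4-(methoxymethoxy)-4'-(2-methylbut-3-en-2-yloxy)-3-prenyl-3'-vinylchalcone) | C=Cc1c(OC(C)(C)C=C)ccc(C(=O)/C=C/c2ccc(OCOC)c(CC=C(C)C)c2)c1O | intermediate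
14 | (E)-1-(5-hydroxy-2,2-dimethyl-2H-chromen-6-yl)-3-[4-(methoxymethoxy)-3-(3-methylbut-2-en-1-yl)phenyl]prop-2-en-1-one (paratocarpin B 4-O-methoxymethyl ether) | CC(C)=CCc1cc(/C=C/C(=O)c2ccc3c(c2O)C=CC(C)(C)O3)ccc1OCOC | intermediate
15 | paratocarpin B, (E)-1-(5-hydroxy-2,2-dimethyl-2H-chromen-6-yl)-3-[4-hydroxy-3-(3-methylbut-2-en-1-yl)phenyl]prop-2-en-1-one | CC(C)=CCc1cc(/C=C/C(=O)c2ccc3c(c2O)C=CC(C)(C)O3)ccc1O | target

**Step count**
Total steps: 9. Longest linear sequence: 7 steps (steps 3 to 9, from compound 5 to compound 15).

**Steps most likely to fail, with fallbacks**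

Step 6. Hydrogen uptake may not stop at the alkene stage, or the styrenyl vinyl group may be saturated alongside the alkyne. The fallback avoids the alkyne and the hydrogenation altogether. It sets out from compound 8 and returns at compound 11. Compound 8 would be treated with the reagent tert-butyl 2-methylbut-3-en-2-yl carbonate and Pd(PPh3)4 (cat.) in THF at 0 °C, a palladium-catalysed decarboxylative allylic etherification. Zerovalent palladium ionises the carbonate to a 1,1-dimethyl-π-allyl complex, and the tert-butoxide released after loss of CO2 deprotonates the more acidic 4-OH. The phenoxide should attack the more substituted allyl terminus under kinetic control, so the reaction is stopped at full conversion to keep the branched ether from re-ionising to the linear prenyl ether. This gives compound 11 directly; no new compound arises on this path (F0).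

Step 8. Initiation may be slow at two hindered vinyl groups (a styrene flanked by two oxygen substituents and a vinyl group on a quaternary carbon). Catalyst decay, cross-metathesis at the prenyl group or oligomerisation could then take over. The fallback makes the same bond by the same reaction one stage earlier, where only the two reacting alkenes are present. It sets out from compound 11 and returns at compound 14. Compound 11 with (H2IMes)(PCy3)Cl2Ru=CHPh in dilute CH2Cl2 should close to 1-(5-hydroxy-2,2-dimethyl-2H-chromen-6-yl)ethanone F1. Claisen–Schmidt condensation of this ketone with compound 4 (KOH, EtOH, rt) would then pass through the aldol adduct 3-hydroxy-1-(5-hydroxy-2,2-dimethyl-2H-chromen-6-yl)-3-[4-(methoxymethoxy)-3-(3-methylbut-2-en-1-yl)phenyl]propan-1-one F2, which is not isolated, and give compound 14.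

Step 1. O-alkylation may outrun ortho C-alkylation, and some double alkylation is possible, so little of the phenoxide would be converted into the C-prenyl phenol. The fallback delivers the prenyl group to the ortho carbon by a sigmatropic shift instead. It sets out from compound 1 and returns at compound 3. Compound 1 would be O-alkylated with compound 9 (DBU, CuCl2·2H2O cat., MeCN) to 4-[(2-methylbut-3-yn-2-yl)oxy]benzaldehyde F3. Semihydrogenation (H2, Pd/CaCO3 poisoned with Pb(OAc)2, quinoline) would give 4-[(2-methylbut-3-en-2-yl)oxy]benzaldehyde F4; no other alkene is present here. Heating F4 in N,N-diethylaniline at about 150 °C should bring about aromatic Claisen rearrangement with allylic transposition, placing the 3-methylbut-2-enyl group ortho to the phenol and giving compound 3.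

**Further compounds**
F0 | step 6 | none | none
F1 | step 8 | 1-(5-hydroxy-2,2-dimethyl-2H-chromen-6-yl)ethanone | CC(=O)c1ccc2c(c1O)C=CC(C)(C)O2
F2 | step 8 | 3-hydroxy-1-(5-hydroxy-2,2-dimethyl-2H-chromen-6-yl)-3-[4-(methoxymethoxy)-3-(3-methylbut-2-en-1-yl)phenyl]propan-1-one (racemic aldol adduct, not isolated) | CC(C)=CCc1cc(C(O)CC(=O)c2ccc3c(c2O)C=CC(C)(C)O3)ccc1OCOC
F3 | step 1 | 4-[(2-methylbut-3-yn-2-yl)oxy]benzaldehyde | C#CC(C)(C)Oc1ccc(C=O)cc1
F4 | step 1 | 4-[(2-methylbut-3-en-2-yl)oxy]benzaldehyde | C=CC(C)(C)Oc1ccc(C=O)cc1
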